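**Retrosynthetic overview**

1. 20 ⇐ 19 by cleavage of the two MOM ethers on ring B. Ring B is bought as an acetophenone; rings C and A do not exist before the key step (flavanone numbering O1, C2–C4, C4a, C5–C8, C8a is used for chain atoms throughout).
2. 19 ⇐ open-chain δ-hydroxy-β-diketone–dioxinone 15 in one pot: ring C closes first through O1–C8a (cyclodehydration), then ring A through C4a–C5 (acylketene ring closure, enolisation to the phloroglucinol).
3. Enabling feature: the oxygens on C4, C8a (O1), C7 and C5 sit on alternate carbons along C4–C4a–C8a–C8–C7–C6–C5 of rings C and A. This perimeter is therefore a folded 1,3,5,7-tetracarbonyl chain whose C2 hydroxyl is δ to the C8a carbonyl and whose C4a is 1,6-related to C5; the prenyl group rides on the C8 methine and can only end up at C8.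
4. 15 ⇐ C4–C4a bond by Claisen acylation of the dianion of prenylated keto-dioxinone 13 (from dioxinone 11, acetyl chloride and prenyl bromide 2) with (S)-β-silyloxy Weinreb amide 10.
5. 10 ⇐ aryl β-keto ester 7 by asymmetric transfer hydrogenation (sets C2); the 1,1-dimethylallyl group of ring B ⇐ aromatic Claisen rearrangement of the 4-O-prenyl ether of 2,4-dihydroxyacetophenone 1.

Key step: step 13

Assumption: 1, 2 and 11 are taken as commercial, and 13–17 are carried as mixtures of epimers at the carbon that becomes C8, which is harmless because that centre becomes an aromatic carbon.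

Notation: Ar = 2,4-bis(methoxymethoxy)-5-(2-methylbut-3-en-2-yl)phenyl; MOM = methoxymethyl; PPTS = pyridinium p-toluenesulfonate.

**Route**

Step 1
Reactants: 1 1-(2,4-dihydroxyphenyl)ethanone; 2 1-bromo-3-methylbut-2-ene (prenyl bromide)
Product: 3 1-[2-hydroxy-4-(3-methylbut-2-en-1-yloxy)phenyl]ethanone
Conditions: K2CO3, acetone, reflux
Reagents that add atoms: none
Why: Williamson ether synthesis; the 2-hydroxyl is held in a hydrogen bond to the acetyl group, so the free and more acidic 4-hydroxyl should be alkylated selectively.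

Step 2
Reactants: 3 1-[2-hydroxy-4-(3-methylbut-2-en-1-yloxy)phenyl]ethanone
Product: 4 1-[2-(methoxymethoxy)-4-(3-methylbut-2-en-1-yloxy)phenyl]ethanone
Conditions: NaH, MOMCl, DMF, 0 °C → rt
Reagents that add atoms: chloromethyl methyl ether, COCCl
Why: Phenoxide O-alkylation (MOM protection); capping the chelated hydroxyl removes the hydrogen bond that would steer the next rearrangement to C3.

Step 3
Reactants: 4 1-[2-(methoxymethoxy)-4-(3-methylbut-2-en-1-yloxy)phenyl]ethanone
Product: 5 1-[4-hydroxy-2-(methoxymethoxy)-5-(2-methylbut-3-en-2-yl)phenyl]ethanone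
Conditions: EtOH–H2O (4:1), 130 °C, sealed tube
Reagents that add atoms: none
Why: Aromatic Claisen rearrangement ([3,3]-sigmatropic shift), which turns the O-prenyl group into a C-(1,1-dimethylallyl) group at an ortho carbon; the open C5 position is expected to be preferred over C3, which is flanked by two oxygen substituents.

Step 4
Reactants: 5 1-[4-hydroxy-2-(methoxymethoxy)-5-(2-methylbut-3-en-2-yl)phenyl]ethanone
Product: 6 1-[2,4-bis(methoxymethoxy)-5-(2-methylbut-3-en-2-yl)phenyl]ethanone
Conditions: NaH, MOMCl, DMF, 0 °C → rt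
Reagents that add atoms: chloromethyl methyl ether, COCCl
Why: Phenoxide O-alkylation (MOM protection) of the phenol freed by the rearrangement, which is acidic because it is para to the acetyl group.

Step 5
Reactants: 6 1-[2,4-bis(methoxymethoxy)-5-(2-methylbut-3-en-2-yl)phenyl]ethanone
Product: 7 ethyl 3-Ar-3-oxopropanoate
Conditions: NaH, (EtO)2CO, THF, reflux; then aq. NH4Cl
Reagents that add atoms: diethyl carbonate, CCOC(=O)OCC
Why: Crossed Claisen condensation of the methyl ketone enolate with diethyl carbonate, driven to completion by deprotonation of the β-keto ester formed.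

Step 6
Reactants: 7 ethyl 3-Ar-3-oxopropanoate
Product: 8 ethyl (3S)-3-Ar-3-hydroxypropanoate
Conditions: RuCl(p-cymene)[(S,S)-TsDPEN] (1 mol %), HCO2H–Et3N (5:2), DMF, 40 °C
Reagents that add atoms: none
Why: Noyori–Ikariya asymmetric transfer hydrogenation; the (S,S) catalyst should deliver hydride to the aryl ketone face that gives the (S) benzylic alcohol, as with simple aryl ketones where the arene is the directing group, and isolated alkenes are not reduced, so the future C2 centre is set here.

Step 7
Reactants: 8 ethyl (3S)-3-Ar-3-hydroxypropanoate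
Product: 9 (3S)-3-Ar-3-hydroxy-N-methoxy-N-methylpropanamide
Conditions: MeNHOMe·HCl, iPrMgCl, THF, −20 → 0 °C; then aq. NH4Cl
Reagents that add atoms: N,O-dimethylhydroxylamine hydrochloride, CNOC.Cl
Why: Weinreb amide formation by aminolysis of the ester with the magnesium amide of N,O-dimethylhydroxylamine; the hydroxyl is only deprotonated and the stereocentre is not involved.

Step 8
Reactants: 9 (3S)-3-Ar-3-hydroxy-N-methoxy-N-methylpropanamide
Product: 10 (3S)-3-Ar-N-methoxy-N-methyl-3-(triethylsilyloxy)propanamide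
Conditions: Et3SiCl, imidazole, DMF, 0 °C
Reagents that add atoms: chlorotriethylsilane, CC[Si](Cl)(CC)CC
Why: Silylation of the secondary alcohol, so that no alkoxide is present during the dianion acylation.

Step 9
Reactants: 11 2,2,6-trimethyl-4H-1,3-dioxin-4-one
Product: 12 2,2-dimethyl-6-(2-oxopropyl)-4H-1,3-dioxin-4-one
Conditions: 11 (2 equiv), LiN(SiMe3)2 (2 equiv), THF, −78 °C; then AcCl (1 equiv), −78 °C; aq. NH4Cl
Reagents that add atoms: acetyl chloride, CC(Cl)=O
Why: Vinylogous Claisen-type C-acylation of the dioxinone lithium dienolate at its γ-carbon; the second equivalent of dienolate takes the acidic proton of the product.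

Step 10
Reactants: 12 2,2-dimethyl-6-(2-oxopropyl)-4H-1,3-dioxin-4-one; 2 1-bromo-3-methylbut-2-ene
Product: 13 2,2-dimethyl-6-(6-methyl-2-oxohept-5-en-3-yl)-4H-1,3-dioxin-4-one (racemic)
Conditions: NaH (1 equiv), THF, 0 °C; then 2, 0 °C → rt
Reagents that add atoms: none
Why: C-Alkylation of a stabilised 1,3-dicarbonyl-type sodium enolate at the carbon flanked by the ketone and the vinylogous ester; the new centre is racemic and is erased on aromatisation.

Step 11
Reactants: 13 2,2-dimethyl-6-(6-methyl-2-oxohept-5-en-3-yl)-4H-1,3-dioxin-4-one; 10 (3S)-3-Ar-N-methoxy-N-methyl-3-(triethylsilyloxy)propanamide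
Product: 14 6-[(1S)-1-Ar-9-methyl-3,5-dioxo-1-(triethylsilyloxy)dec-8-en-6-yl]-2,2-dimethyl-4H-1,3-dioxin-4-one
Conditions: 13 (1.5 equiv), LiN(iPr)2 (3 equiv), THF, −78 → −40 °C; then 10, −78 → −30 °C; aq. NH4Cl
Reagents that add atoms: none
Why: Crossed Claisen acylation of a ketone dianion; the less stabilised methyl-side enolate should attack the Weinreb amide, whose chelated tetrahedral intermediate prevents over-reaction and keeps C4 masked until the quench, and the (S) centre is untouched.

Step 12
Reactants: 14 6-[(1S)-1-Ar-9-methyl-3,5-dioxo-1-(triethylsilyloxy)dec-8-en-6-yl]-2,2-dimethyl-4H-1,3-dioxin-4-one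
Product: 15 6-[(1S)-1-Ar-1-hydroxy-9-methyl-3,5-dioxodec-8-en-6-yl]-2,2-dimethyl-4H-1,3-dioxin-4-one
Conditions: HF·pyridine, pyridine, THF, 0 °C; used crude
Reagents that add atoms: none
Why: Fluoride-mediated desilylation in a buffered, weakly acidic medium that should spare the MOM ethers and the dioxinone and avoids the base that would trigger aldol aromatisation of the diketo-dioxinone; any hemiketal or partly dehydrated material converges in step 13.

Step 13
Reactants: 15 6-[(1S)-1-Ar-1-hydroxy-9-methyl-3,5-dioxodec-8-en-6-yl]-2,2-dimethyl-4H-1,3-dioxin-4-one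
Product: 19 (2S)-2-Ar-5,7-dihydroxy-8-(3-methylbut-2-en-1-yl)-2,3-dihydro-4H-chromen-4-one, via dihydropyranone–dioxinone 16 (not isolated), via acylketene 17 (not isolated), via cyclohexadienone tautomer 18 (not isolated)
Conditions: PPTS (0.2 equiv), 4 Å MS, toluene (0.005 M), 50 °C; then 110 °C
Reagents that add atoms: none
Why: Proposed new method: at 50 °C the weak acid lets the C2 hydroxyl add to the C8a carbonyl (6-exo-trig hemiketalisation) and water is lost, closing ring C through O1–C8a to give the 2,3-dihydro-4H-pyran-4-one 16, which is the known cyclodehydration of δ-hydroxy-β-diketones. At 110 °C the dioxinone loses acetone by retro-[4+2] to give acylketene 17, the known thermolysis used in ketene-trapping aromatisations of diketo-dioxinones. Enolisation of the C7 ketone towards C8 makes 17 a dienylketene whose 6π-electrocyclisation (equivalently, attack of the nucleophilic vinylogous-ester carbon C4a on the ketene carbon C5) closes the six-membered ring A through C4a–C5 to give 18, which enolises to the phloroglucinol 19; the closest known reaction type is the terminal electrocyclisation of vinylketene–alkyne benzannulations. No new stereocentre is formed: C2 keeps its (S) configuration because its C–O bond is never broken, and the C8 centre is destroyed on aromatisation. The step needs O-cyclisation to precede ketene release and C4a–C5 closure to beat O-acylation: the dioxinone is inert at 50 °C, once ring C exists no oxygen can reach the ketene through a ring smaller than eight atoms, the base-induced C6-to-C4 aldol aromatisation is shut off because no base is present and both ketones have become a vinylogous ester, and high dilution suppresses intermolecular acylation by product phenols. The prenyl group can only appear at C8 because its carbon is already bonded to C8a in the chain.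

Step 14
Reactants: 19 (2S)-2-Ar-5,7-dihydroxy-8-(3-methylbut-2-en-1-yl)-2,3-dihydro-4H-chromen-4-one
Product: 20 (2S)-2-[2,4-dihydroxy-5-(2-methylbut-3-en-2-yl)phenyl]-5,7-dihydroxy-8-(3-methylbut-2-en-1-yl)-2,3-dihydro-4H-chromen-4-one (AChE-IN-17)
Conditions: HCl (2 M in MeOH), 40 °C
Reagents that add atoms: none
Why: Acid-catalysed acetal exchange (MOM cleavage) with methanol as acceptor, kept mild so that the prenyl and 1,1-dimethylallyl groups should not cyclise onto their neighbouring phenols and C2 should not epimerise.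

**Compound list** (Ar as defined above)

1 | 1-(2,4-dihydroxyphenyl)ethanone | CC(=O)c1ccc(O)cc1O | starting material
2 | 1-bromo-3-methylbut-2-ene | CC(C)=CCBr | starting material
3 | 1-[2-hydroxy-4-(3-methylbut-2-en-1-yloxy)phenyl]ethanone | CC(=O)c1ccc(OCC=C(C)C)cc1O | intermediate
4 | 1-[2-(methoxymethoxy)-4-(3-methylbut-2-en-1-yloxy)phenyl]ethanone | CC(=O)c1ccc(OCC=C(C)C)cc1OCOC | intermediate
5 | 1-[4-hydroxy-2-(methoxymethoxy)-5-(2-methylbut-3-en-2-yl)phenyl]ethanone | CC(=O)c1cc(C(C)(C)C=C)c(O)cc1OCOC | intermediate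
6 | 1-[2,4-bis(methoxymethoxy)-5-(2-methylbut-3-en-2-yl)phenyl]ethanone | CC(=O)c1cc(C(C)(C)C=C)c(OCOC)cc1OCOC | intermediate
7 | ethyl 3-[2,4-bis(methoxymethoxy)-5-(2-methylbut-3-en-2-yl)phenyl]-3-oxopropanoate | CCOC(=O)CC(=O)c1cc(C(C)(C)C=C)c(OCOC)cc1OCOC | intermediate
8 | ethyl (3S)-3-[2,4-bis(methoxymethoxy)-5-(2-methylbut-3-en-2-yl)phenyl]-3-hydroxypropanoate | CCOC(=O)C[C@H](O)c1cc(C(C)(C)C=C)c(OCOC)cc1OCOC | intermediate
9 | (3S)-3-[2,4-bis(methoxymethoxy)-5-(2-methylbut-3-en-2-yl)phenyl]-3-hydroxy-N-methoxy-N-methylpropanamide | CON(C)C(=O)C[C@H](O)c1cc(C(C)(C)C=C)c(OCOC)cc1OCOC | intermediate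
10 | (3S)-3-[2,4-bis(methoxymethoxy)-5-(2-methylbut-3-en-2-yl)phenyl]-N-methoxy-N-methyl-3-(triethylsilyloxy)propanamide | CON(C)C(=O)C[C@H](O[Si](CC)(CC)CC)c1cc(C(C)(C)C=C)c(OCOC)cc1OCOC | intermediate
11 | 2,2,6-trimethyl-4H-1,3-dioxin-4-one | CC1=CC(=O)OC(C)(C)O1 | starting material
12 | 2,2-dimethyl-6-(2-oxopropyl)-4H-1,3-dioxin-4-one | CC(=O)CC1=CC(=O)OC(C)(C)O1 | intermediate
13 | 2,2-dimethyl-6-(6-methyl-2-oxohept-5-en-3-yl)-4H-1,3-dioxin-4-one (racemic) | CC(=O)C(CC=C(C)C)C1=CC(=O)OC(C)(C)O1 | intermediate
14 | 6-[(1S)-1-Ar-9-methyl-3,5-dioxo-1-(triethylsilyloxy)dec-8-en-6-yl]-2,2-dimethyl-4H-1,3-dioxin-4-one (both epimers at chain C6) | CC(C)=CCC(C(=O)CC(=O)C[C@H](O[Si](CC)(CC)CC)c1cc(C(C)(C)C=C)c(OCOC)cc1OCOC)C1=CC(=O)OC(C)(C)O1 | intermediate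
15 | 6-[(1S)-1-Ar-1-hydroxy-9-methyl-3,5-dioxodec-8-en-6-yl]-2,2-dimethyl-4H-1,3-dioxin-4-one (both epimers at chain C6) | CC(C)=CCC(C(=O)CC(=O)C[C@H](O)c1cc(C(C)(C)C=C)c(OCOC)cc1OCOC)C1=CC(=O)OC(C)(C)O1 | intermediate
16 | 6-{1-[(2S)-2-Ar-4-oxo-3,4-dihydro-2H-pyran-6-yl]-4-methylpent-3-en-1-yl}-2,2-dimethyl-4H-1,3-dioxin-4-one | CC(C)=CCC(C1=CC(=O)C[C@@H](c2cc(C(C)(C)C=C)c(OCOC)cc2OCOC)O1)C1=CC(=O)OC(C)(C)O1 | intermediate (not isolated)
17 | 4-[(2S)-2-Ar-4-oxo-3,4-dihydro-2H-pyran-6-yl]-7-methylocta-1,6-diene-1,3-dione (acylketene) | CC(C)=CCC(C(=O)C=C=O)C1=CC(=O)C[C@@H](c2cc(C(C)(C)C=C)c(OCOC)cc2OCOC)O1 | intermediate (not isolated)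
18 | (2S)-2-Ar-7-hydroxy-8-(3-methylbut-2-en-1-yl)-2,3-dihydro-4H-chromene-4,5(4aH)-dione (either epimer at C4a) | O=C1C[C@@H](c2cc(C(C)(C)C=C)c(OCOC)cc2OCOC)OC2=C(CC=C(C)C)C(O)=CC(=O)C12 | intermediate (not isolated)
19 | (2S)-2-[2,4-bis(methoxymethoxy)-5-(2-methylbut-3-en-2-yl)phenyl]-5,7-dihydroxy-8-(3-methylbut-2-en-1-yl)-2,3-dihydro-4H-chromen-4-one | C=CC(C)(C)c1cc([C@@H]2CC(=O)c3c(O)cc(O)c(CC=C(C)C)c3O2)c(OCOC)cc1OCOC | intermediate
20 | (2S)-2-[2,4-dihydroxy-5-(2-methylbut-3-en-2-yl)phenyl]-5,7-dihydroxy-8-(3-methylbut-2-en-1-yl)-2,3-dihydro-4H-chromen-4-one | C=CC(C)(C)c1cc([C@@H]2CC(=O)c3c(O)cc(O)c(CC=C(C)C)c3O2)c(O)cc1O | target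

**Step count**

Total: 14 steps. Longest linear sequence: 12 steps (steps 1–8, then 11–14); the dioxinone branch (steps 9–10) joins at step 11.

**Steps most likely to fail**

1. Step 13. The acylketene may be consumed by intermolecular acylation or dimerisation faster than the intramolecular C4a–C5 closure, or ketene release may begin before ring C is fully closed, so that an enol oxygen captures the ketene as a pyranone. Fallback (known reactions, stepwise and anionic): set out from 15, stop after the PPTS stage and isolate the dihydropyranone 16 (acid-catalysed cyclodehydration of a δ-hydroxy-β-diketone). Heat 16 with methanol in toluene at 110 °C so that the acylketene is captured as the β-keto ester methyl 4-[(2S)-2-Ar-4-oxo-3,4-dihydro-2H-pyran-6-yl]-7-methyl-3-oxooct-6-enoate F1 (dioxinone alcoholysis). Close ring A by intramolecular Claisen (Dieckmann-type) condensation of F1 with Mg(OMe)2 in methanol, the reaction by which 3,5,7-triketo esters are closed to acylphloroglucinols; this returns to the route at 19.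

2. Step 3. The allyl unit may migrate to C3 instead of C5, the prenyl ether may be lost by solvolysis because the para-acetyl phenoxide is a good leaving group, or the product may rearrange further on prolonged heating. Fallback: set out from 1 and brominate at C5 (NBS, MeCN, 0 °C) to give 1-(5-bromo-2,4-dihydroxyphenyl)ethanone F2. Protect both phenols (NaH, MOMCl, DMF) to give 1-[5-bromo-2,4-bis(methoxymethoxy)phenyl]ethanone F3. Install the tertiary allyl group by a ligand-controlled γ-selective Suzuki–Miyaura coupling with 3-methylbut-2-en-1-ylboronic acid pinacol ester (Pd(OAc)2, bulky biarylphosphine ligand chosen for the branched isomer, K3PO4, THF–H2O); this returns to the route at 6, with the position of the new C–C bond fixed by the halogen and no sigmatropic step.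

3. Step 11. The hindered dianion may act as a base towards the amide (enolisation followed by β-elimination of the silyloxy group) or may acylate too slowly to compete with its own decomposition. Fallback: set out from 10 and reduce the Weinreb amide (iBu2AlH, THF, −78 °C) to (3S)-3-Ar-3-(triethylsilyloxy)propanal F4. Add F4 to the same dianion of 13 in an aldol reaction to give 6-[(1S)-1-Ar-3-hydroxy-9-methyl-5-oxo-1-(triethylsilyloxy)dec-8-en-6-yl]-2,2-dimethyl-4H-1,3-dioxin-4-one F5 (mixture of diastereomers). Oxidise the new secondary alcohol with Dess–Martin periodinane; this returns to the route at 14, the aldehyde being a much better electrophile for the dianion than the amide, at the cost of one oxidation.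

**Further compounds**

F1 | step 13 | methyl 4-[(2S)-2-Ar-4-oxo-3,4-dihydro-2H-pyran-6-yl]-7-methyl-3-oxooct-6-enoate | COC(=O)CC(=O)C(CC=C(C)C)C1=CC(=O)C[C@@H](c2cc(C(C)(C)C=C)c(OCOC)cc2OCOC)O1
F2 | step 3 | 1-(5-bromo-2,4-dihydroxyphenyl)ethanone | CC(=O)c1cc(Br)c(O)cc1O
F3 | step 3 | 1-[5-bromo-2,4-bis(methoxymethoxy)phenyl]ethanone | CC(=O)c1cc(Br)c(OCOC)cc1OCOC
F4 | step 11 | (3S)-3-Ar-3-(triethylsilyloxy)propanal | O=CC[C@H](O[Si](CC)(CC)CC)c1cc(C(C)(C)C=C)c(OCOC)cc1OCOC
F5 | step 11 | 6-[(1S)-1-Ar-3-hydroxy-9-methyl-5-oxo-1-(triethylsilyloxy)dec-8-en-6-yl]-2,2-dimethyl-4H-1,3-dioxin-4-one | CC(C)=CCC(C(=O)CC(O)C[C@H](O[Si](CC)(CC)CC)c1cc(C(C)(C)C=C)c(OCOC)cc1OCOC)C1=CC(=O)OC(C)(C)O1
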